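**Assumption:** Agrimol F has no stereocentres or stereogenic axes, so it is achiral and there is no enantiomer to control. The ring substitution pattern is fixed by the route's regiochemistry instead.

## Retrosynthetic overview
1. No rings are formed. Every ring is a purchased arene (phloroglucinol, 3,5-dihydroxyanisole), and the route only substitutes them.
2. The two aryl C–CH3 bonds are made last. The trimer 12 leaves exactly one free ring C–H on each end ring, so a double Mannich aminomethylation followed by C–N hydrogenolysis is unambiguous. This inverts the usual order, in which methyl groups are pre-installed on the end units.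
3. The two Ar–CH2–Ar bonds are made by iterative ortho-quinone methide (o-QM) transfer. A Mannich base of each acyl-resorcinol end unit (9, 10) alkylates the central butyrylphloroglucinol 3. The acetyl end goes on first, with 3 in excess, and the butyryl end second.
4. The end units come from 3,5-dihydroxyanisole by BF₃-mediated acylation followed by C-3 Mannich aminomethylation. The central unit comes from phloroglucinol by Hoesch acylation.

## Route

**Step 1**
Reactants: 1 phloroglucinol; 2 butyronitrile
Product: 3 2′,4′,6′-trihydroxybutyrophenone
Conditions: ZnCl₂, HCl(g), Et₂O, 0 °C; then H₂O, reflux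
Reagents that add atoms: butyronitrile (CCCC#N, this is 2); water (O)
Why: Hoesch acylation, where the ketimine hydrochloride is hydrolysed to the ketone. Phloroglucinol is fully symmetric, so there is no regiochemical issue.

**Step 2**
Reactants: 4 3,5-dihydroxyanisole; 5 acetic acid
Product: 6 1-(2,4-dihydroxy-6-methoxyphenyl)ethan-1-one
Conditions: BF₃·OEt₂, 85 °C
Reagents that add atoms: acetic acid (CC(=O)O, this is 5)
Why: BF₃-mediated Friedel–Crafts acylation goes to C-2, which is ortho to OMe and OH and para to the other OH. This is the resorcinol "4-position", not the hindered C-4 between the two OH groups. I assume this is the major regioisomer and that the minor one is separable.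

**Step 3**
Reactants: 4; 7 butyric acid
Product: 8 1-(2,4-dihydroxy-6-methoxyphenyl)butan-1-one
Conditions: BF₃·OEt₂, 85 °C
Reagents that add atoms: butyric acid (CCCC(=O)O, this is 7)
Why: same BF₃-mediated Friedel–Crafts acylation as Step 2, with the same regiochemical reasoning.

**Step 4**
Reactants: 6
Product: 9 1-[3-(dimethylaminomethyl)-2,4-dihydroxy-6-methoxyphenyl]ethan-1-one
Conditions: 37% aq. HCHO, 40% aq. Me₂NH, EtOH, 25 → 50 °C
Reagents that add atoms: formaldehyde (C=O); dimethylamine (CNC)
Why: Mannich reaction. Aminomethylation is reversible, and the thermodynamic site is C-3 between the two OH groups, where the zwitterion is best stabilised. The free position flanked by OMe and OH is less favoured.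

**Step 5**
Reactants: 8
Product: 10 1-[3-(dimethylaminomethyl)-2,4-dihydroxy-6-methoxyphenyl]butan-1-one
Conditions: 37% aq. HCHO, 40% aq. Me₂NH, EtOH, 25 → 50 °C
Reagents that add atoms: formaldehyde (C=O); dimethylamine (CNC)
Why: same Mannich reaction and regiochemical argument as Step 4.

**Step 6**
Reactants: 9; 3 (3 equiv)
Product: 11 acetyl-end/central dimer, 1-{3-[(3-butanoyl-2,4,6-trihydroxyphenyl)methyl]-2,4-dihydroxy-6-methoxyphenyl}ethan-1-one with one free central C–H
Conditions: 1,4-dioxane, 95 °C, sealed tube, 16 h
Reagents that add atoms: none (HNMe₂ is lost)
Why: thermal retro-Mannich loss of HNMe₂ gives an o-QM, and 1,4-addition of the most nucleophilic carbon of 3 forms the diarylmethane bond. The excess of 3 suppresses bis-benzylation and self-condensation. The central ring is symmetric, so there is no stereochemical or regiochemical issue on it.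

**Step 7**
Reactants: 11; 10 (1.05 equiv)
Product: 12 trimer with both methyl groups still missing
Conditions: 1,4-dioxane, 95 °C, sealed tube, 16 h
Reagents that add atoms: none (HNMe₂ is lost)
Why: the same o-QM transfer alkylates the remaining central position of 11 at its only free C–H between two OH groups. This completes the Ac/Bu-differentiated trimer without statistics, because the two end units are introduced in separate steps.

**Step 8**
Reactants: 12
Product: 13 bis-Mannich base, aminomethylated at both end-ring C–H sites
Conditions: Me₂N⁺=CH₂ I⁻ (3 equiv), MeCN, 25 → 50 °C; then aq. NaHCO₃ work-up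
Reagents that add atoms: Eschenmoser's salt (C[N+](C)=C.[I-])
Why: electrophilic aminomethylation (Mannich). 12 has only one free arene C–H per end ring, flanked by OMe and OH, and the central ring is fully substituted. Each methyl is therefore placed unambiguously next to the OMe group.

**Step 9**
Reactants: 13
Product: 14 Agrimol F
Conditions: H₂ (1 atm), 10% Pd/C, EtOH, AcOH (cat.), 25 °C
Reagents that add atoms: none (H₂ adds only hydrogen)
Why: hydrogenolysis of the benzylic C–N bond of ortho-hydroxybenzylamines converts CH₂NMe₂ to CH₃ (reductive deamination, with the o-QM as a possible intermediate). Chelated, 2,6-disubstituted aryl ketones and the aryl ethers survive, and no stereocentres exist.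

## Checks (corrected before writing)
- The product SMILES of Step 9 equals the target. The central ring carries butyryl, 2,4,6-OH, and CH₂ at C-3 and C-5. Each end ring has CH₂, two OH groups, CH₃, OMe and an acyl group. The OMe sits between CH₃ and acyl, and CH₃ is flanked by OMe and OH. One end ring carries acetyl and the other butyryl.
- Atom balance holds at every step. The C₃₂H₃₆O₁₂ trimer 12 gains two CH₂NMe₂ groups in Step 8, and each is reduced to CH₃ in Step 9.
- Conditions are compatible with the functional groups. No BCl₃ or AlCl₃ is used after the OMe groups are installed, so ortho-acyl OMe demethylation is avoided. Only the Step 9 hydrogenolysis is reductive, and it leaves the ketones untouched.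

## Compound list
1 | phloroglucinol | Oc1cc(O)cc(O)c1 | starting material
2 | butyronitrile | CCCC#N | starting material
3 | 2′,4′,6′-trihydroxybutyrophenone | CCCC(=O)c1c(O)cc(O)cc1O | intermediate
4 | 3,5-dihydroxyanisole | COc1cc(O)cc(O)c1 | starting material
5 | acetic acid | CC(=O)O | starting material
6 | 1-(2,4-dihydroxy-6-methoxyphenyl)ethanone | CC(=O)c1c(OC)cc(O)cc1O | intermediate
7 | butyric acid | CCCC(=O)O | starting material
8 | 1-(2,4-dihydroxy-6-methoxyphenyl)butan-1-one | CCCC(=O)c1c(OC)cc(O)cc1O | intermediate
9 | acetyl-end Mannich base | CC(=O)c1c(OC)cc(O)c(CN(C)C)c1O | intermediate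
10 | butyryl-end Mannich base | CCCC(=O)c1c(OC)cc(O)c(CN(C)C)c1O | intermediate
11 | acetyl-end/central dimer | CC(=O)c1c(OC)cc(O)c(Cc2c(O)cc(O)c(C(=O)CCC)c2O)c1O | intermediate
12 | trimer without methyl groups | CC(=O)c1c(OC)cc(O)c(Cc2c(O)c(Cc3c(O)cc(OC)c(C(=O)CCC)c3O)c(O)c(C(=O)CCC)c2O)c1O | intermediate
13 | bis-Mannich trimer | CC(=O)c1c(OC)c(CN(C)C)c(O)c(Cc2c(O)c(Cc3c(O)c(CN(C)C)c(OC)c(C(=O)CCC)c3O)c(O)c(C(=O)CCC)c2O)c1O | intermediate
14 | Agrimol F (achiral, no stereocentres) | CCCC(=O)c1c(O)c(Cc2c(O)c(C)c(OC)c(C(C)=O)c2O)c(O)c(Cc2c(O)c(C)c(OC)c(C(=O)CCC)c2O)c1O | target

## Summary
Total steps: 9. Longest linear sequence: 6 (Step 2 → 4 → 6 → 7 → 8 → 9).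

Three steps most likely to fail:
1. **Steps 8–9, late double C-methylation.** The hindered, moderately deactivated end-ring sites may aminomethylate incompletely, and o-QM oligomerisation is possible.
   - Fallback: install the methyl groups on the end units before coupling. Build each end ring by sequential directed ortho-metalation of 1-methoxy-3,5-bis(MOMO)benzene: C-4 is formylated to serve as the benzylic handle, then CH₃ is added, then the acyl group. Couple to 3 as in Steps 6–7.
2. **Step 7, second o-QM coupling.** The site on the central ring of 11 is crowded, and the o-QM from 10 can also alkylate the free end-ring C–H of 11 or of the product.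
   - Fallback: reverse polarity. Form the central 3,5-bis(aminomethyl) Mannich base of 3 and couple it stepwise to the end-unit nucleophiles. Alternatively, form each diarylmethane bond by condensing an end-unit 3-formyl derivative with 3 and then reducing (Et₃SiH/TFA).
3. **Steps 4–5 (and 2–3), regioselectivity.** Aminomethylation must occur between the two OH groups (C-3), not between OH and OMe, and acylation must occur at C-2 of 3,5-dihydroxyanisole. The wrong isomer would give a constitutional isomer of the target.
   - Fallback: build the end units from 2,4,6-trihydroxyacylbenzenes (the phloroacetophenone/butyrophenone analogues). Protect the para-OH as its benzyl ether, mono-methylate one ortho-OH, and remove the benzyl group by hydrogenolysis. Take the C-3 Mannich site from these units with the regiochemistry fixed by protection.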